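**Retrosynthetic overview**
- The feature the plan rests on is ring A, the phenol ring. It has four contiguous C–Br carbons (C3–C6) lying between two adjacent oxygen-bearing carbons, C1 (OH) and C2 (OAr).
- Target 15 comes from aryl boronate 14 by C–B to C–O oxidation; boron stands in for the C1 hydroxyl.
- Ring A of 14 is cut at C2–C3 and C1–C6 into tetrabromothiophene 1,1-dioxide 12 (C3–C6 with all four Br) and the aryloxy-alkynylboronate 9 (C1–B, C2–OAr), joined by [4+2] cycloaddition and loss of SO2.
- 9 comes from 2-bromophenol 1 through dichlorovinyl ether 4 and lithium acetylide 7; 12 comes from tetrabromothiophene 10 by peracid oxidation.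
- Ring B is bought; ring A is the only ring formed (step 4), and the diaryl ether C–O bond exists before ring A does.

Key step: step 4

Assumption: the target has no stereocentre and no configurationally stable axis (freely rotating diaryl ether), so it is achiral and the single-enantiomer requirement places no demand on the route.

**Route**

Step 1
Reactants: 1 2-bromophenol; 2 trichloroethylene
Product: 4 (E)-1-bromo-2-[(1,2-dichloroethenyl)oxy]benzene, via dichloroacetylene 3 (not isolated)
Conditions: K2CO3, DMF, 70 °C
Reagents that add atoms: none
Why: Carbonate dehydrochlorinates trichloroethylene to dichloroacetylene 3, and the phenoxide adds to it with anti protonation (nucleophilic addition to a haloalkyne, the standard O-dichlorovinylation of phenols) to give the E ether, the aryl bromide taking no part.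

Step 2
Reactants: 4 (E)-1-bromo-2-[(1,2-dichloroethenyl)oxy]benzene; 5 2-isopropoxy-4,4,5,5-tetramethyl-1,3,2-dioxaborolane
Product: 9 2-[(2-bromophenoxy)ethynyl]-4,4,5,5-tetramethyl-1,3,2-dioxaborolane, via chloroalkynyl ether 6 (not isolated), via lithium aryloxyacetylide 7 (not isolated), via lithium borate complex 8 (not isolated)
Conditions: n-BuLi (2.05 equiv, titrated), Et2O, −78 → −40 °C; 5, −78 °C; HCl·Et2O (1.0 equiv), −78 °C → rt; filtered from LiCl under Ar and used crude
Reagents that add atoms: none
Why: n-BuLi removes the vinylic hydrogen of 4, loss of LiCl gives chloroalkyne 6 and chlorine–lithium exchange gives acetylide 7 (the usual dichlorovinyl ether route to ynol ethers), which is borylated with 5 through ate complex 8 and released by one equivalent of anhydrous HCl (standard synthesis of pinacol alkynylboronates from lithium acetylides), bromine–lithium exchange of the aryl bromide with n-BuLi being slow in diethyl ether at −78 °C.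

Step 3
Reactants: 10 tetrabromothiophene
Product: 12 2,3,4,5-tetrabromothiophene 1,1-dioxide, via tetrabromothiophene 1-oxide 11 (not isolated)
Conditions: CF3CO3H (from (CF3CO)2O and 50% H2O2), CH2Cl2, 0 °C → rt
Reagents that add atoms: trifluoroperacetic acid, OOC(=O)C(F)(F)F (made in the flask from hydrogen peroxide, OO, and trifluoroacetic anhydride)
Why: The strong peracid oxidises the electron-poor thiophene sulfur to the S-oxide 11 and on to the sulfone (thiophene to thiophene 1,1-dioxide oxidation, as practised on tetrachlorothiophene), the second oxidation being faster than the first and the C–Br bonds inert.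

Step 4
Reactants: 9 2-[(2-bromophenoxy)ethynyl]-4,4,5,5-tetramethyl-1,3,2-dioxaborolane; 12 2,3,4,5-tetrabromothiophene 1,1-dioxide
Product: 14 2-[2,3,4,5-tetrabromo-6-(2-bromophenoxy)phenyl]-4,4,5,5-tetramethyl-1,3,2-dioxaborolane, via bridged sulfone cycloadduct 13 (not isolated)
Conditions: 9 (1.3 equiv), dry PhMe, 60 → 100 °C, Ar sweep
Reagents that add atoms: none
Why: Proposed new method: the non-aromatic diene of 12, its LUMO lowered by the sulfonyl group and four bromines, should add across its C2 and C5 to the oxygen-activated triple bond of 9 in a concerted, asynchronous inverse-electron-demand [4+2] cycloaddition, and the 7-thiabicyclo[2.2.1]heptadiene 7,7-dioxide 13 should then lose SO2 by thermally allowed cheletropic extrusion, driven by aromatisation. The closest known reaction types are the benzannulation of tetrachlorothiophene 1,1-dioxide with alkynes to tetrachlorobenzenes and the cycloaddition–extrusion benzannulations of alkynylboronates with cyclopentadienones and 2-pyranones; a 1-aryloxy-alkynylboronate has not served as the 2π partner. Ring A is closed as a six-membered carbocycle by intermolecular union of the four diene carbons (C3–C6 of the target) with the two alkyne carbons (C1 and C2), both σ-bonds (C2–C3 and C1–C6) forming in the same step and not by an exo or endo cyclisation of a chain. No stereocentre is set, since the two bridgehead carbons of racemic 13 become sp2 on extrusion. The only selectivity needed is chemoselectivity, cycloaddition against self-dimerisation of 12 and against stepwise [2+2] addition or hydrolysis of the ynol ether: the bromines at C2 and C5 of 12 slow its dimerisation, the oxygen lone pair raises the alkyne HOMO, and excess 9 in a dry non-polar solvent favours the concerted path, while regiochemistry is moot because 12 is C2v-symmetric.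

Step 5
Reactants: 14 2-[2,3,4,5-tetrabromo-6-(2-bromophenoxy)phenyl]-4,4,5,5-tetramethyl-1,3,2-dioxaborolane
Product: 15 3,4,5,6-tetrabromo-2-(2-bromophenoxy)phenol
Conditions: 30% H2O2, aq NaOH, THF, 0 °C → rt; then 1 M HCl
Reagents that add atoms: hydrogen peroxide, OO
Why: Hydroperoxide adds to boron and the aryl group migrates from boron to oxygen (oxidation of an arylboronic ester to a phenol), after which the borate hydrolyses; attack of the α-nucleophile at 0 °C is expected to outrun protodeboronation, and the aryl bromides and the diaryl ether are inert.

**Compound list**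
1 | 2-bromophenol | Oc1ccccc1Br | starting material
2 | trichloroethylene | ClC=C(Cl)Cl | starting material
3 | dichloroacetylene | ClC#CCl | intermediate (not isolated)
4 | (E)-1-bromo-2-[(1,2-dichloroethenyl)oxy]benzene | Cl/C=C(Cl)\Oc1ccccc1Br | intermediate
5 | 2-isopropoxy-4,4,5,5-tetramethyl-1,3,2-dioxaborolane | CC(C)OB1OC(C)(C)C(C)(C)O1 | starting material
6 | 1-bromo-2-[(chloroethynyl)oxy]benzene | ClC#COc1ccccc1Br | intermediate (not isolated)
7 | lithium (2-bromophenoxy)acetylide | [Li]C#COc1ccccc1Br | intermediate (not isolated)
8 | lithium [(2-bromophenoxy)ethynyl](isopropoxy)(pinacolato)borate | [Li+].CC(C)O[B-]1(OC(C)(C)C(C)(C)O1)C#COc1ccccc1Br | intermediate (not isolated)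
9 | 2-[(2-bromophenoxy)ethynyl]-4,4,5,5-tetramethyl-1,3,2-dioxaborolane | CC1(C)OB(OC1(C)C)C#COc1ccccc1Br | intermediate
10 | tetrabromothiophene | Brc1sc(Br)c(Br)c1Br | starting material
11 | 2,3,4,5-tetrabromothiophene 1-oxide | O=S1C(Br)=C(Br)C(Br)=C1Br | intermediate (not isolated)
12 | 2,3,4,5-tetrabromothiophene 1,1-dioxide | O=S1(=O)C(Br)=C(Br)C(Br)=C1Br | intermediate
13 | 2-[1,4,5,6-tetrabromo-3-(2-bromophenoxy)-7,7-dioxo-7-thiabicyclo[2.2.1]hepta-2,5-dien-2-yl]-4,4,5,5-tetramethyl-1,3,2-dioxaborolane (racemic, transient; the bicycle allows only one relative configuration) | O=S1(=O)C2(Br)C(Br)=C(Br)C1(Br)C(Oc3ccccc3Br)=C2B4OC(C)(C)C(C)(C)O4 | intermediate (not isolated)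
14 | 2-[2,3,4,5-tetrabromo-6-(2-bromophenoxy)phenyl]-4,4,5,5-tetramethyl-1,3,2-dioxaborolane | CC1(C)OB(OC1(C)C)c1c(Br)c(Br)c(Br)c(Br)c1Oc1ccccc1Br | intermediate
15 | 3,4,5,6-tetrabromo-2-(2-bromophenoxy)phenol | Oc1c(Br)c(Br)c(Br)c(Br)c1Oc1ccccc1Br | target

**Step count**
Total: 5 steps. Longest linear sequence: 4 steps (1, 2, 4, 5); step 3 is a one-step branch.

**Steps most likely to fail**

Step 4 (key step, proposed new method). The push–pull alkyne may be lost to hydrolysis, protodeboronation or oligomerisation before it is trapped. Stepwise zwitterionic addition at the vinyl sulfone may compete with the concerted cycloaddition, and crowding at the boron-bearing alkyne carbon may slow the addition until the sulfone decomposes. The fallback uses known reaction types, sets out from lithium acetylide 7 and comes back at aryl boronate 14; boron is brought in after ring A is built. Acetylide 7, made as in step 2, is quenched with aqueous NH4Cl to give 1-bromo-2-(ethynyloxy)benzene F1. This terminal ynol ether, less hindered and free of the labile C–B bond, is heated with sulfone 12 in toluene. The bridged sulfone 1,4,5,6-tetrabromo-2-(2-bromophenoxy)-7-thiabicyclo[2.2.1]hepta-2,5-diene 7,7-dioxide F2 should lose SO2 to give 1,2,3,4-tetrabromo-5-(2-bromophenoxy)benzene F3 (alkyne benzannulation of a tetrahalothiophene dioxide). The single ring-A hydrogen of F3, flanked by the aryloxy oxygen and a bromine, is removed with TMPMgCl·LiCl in THF at −40 °C; an amide base causes no halogen–metal exchange. The resulting [2,3,4,5-tetrabromo-6-(2-bromophenoxy)phenyl]magnesium chloride F4 is trapped with borate 5 to give 14.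

Step 2. Bromine–lithium exchange on the aryl ring may compete with the deprotonation and chlorine–lithium exchange, and HCl may add across the ynol ether when the ate complex is protonated. The fallback sets out from 1 and comes back at acetylide 7, using only eliminations with non-exchanging bases. Phenol 1 is O-vinylated with 2,4,6-trivinylcyclotriboroxane–pyridine, Cu(OAc)2 and pyridine in CH2Cl2 at rt (Chan–Lam-type coupling) to give 1-bromo-2-(ethenyloxy)benzene F5. Bromine in CH2Cl2 at −78 °C adds to the enol ether double bond to give racemic 1-bromo-2-(1,2-dibromoethoxy)benzene F6. i-Pr2NEt removes HBr through the labile α-bromo ether to give (Z)-1-bromo-2-[(2-bromoethenyl)oxy]benzene F7. LDA (2.1 equiv, THF, −78 °C) eliminates the second HBr and deprotonates the transient terminal alkyne 1-bromo-2-(ethynyloxy)benzene F1, giving 7. The borylation then follows as in step 2, with Me3SiCl in place of HCl to break up the ate complex if acid is the problem.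

Step 5. Base-mediated protodeboronation of the doubly ortho-substituted, electron-poor aryl boronate may outrun the boron-to-oxygen shift, and attack of hydroperoxide on the hindered boron may be slow. The fallback replaces the boron oxidation by electrophilic oxygenation of an arylmetal; it sets out from 7 and comes back at 15. Acetylide 7 is taken through the terminal ynol ether 1-bromo-2-(ethynyloxy)benzene F1 and 1,2,3,4-tetrabromo-5-(2-bromophenoxy)benzene F3 to [2,3,4,5-tetrabromo-6-(2-bromophenoxy)phenyl]magnesium chloride F4, as in the fallback for step 4. Any 14 that has lost its boron is F3 and enters at the same point. F4 is treated with bis(trimethylsilyl) peroxide in THF at −40 °C → rt to give trimethyl[2,3,4,5-tetrabromo-6-(2-bromophenoxy)phenoxy]silane F8 (electrophilic hydroxylation of an aryl Grignard reagent). Dilute HCl in MeOH during work-up cleaves the silyl ether to 15.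

**Further compounds**
F1 | step 4 | 1-bromo-2-(ethynyloxy)benzene | C#COc1ccccc1Br
F2 | step 4 | 1,4,5,6-tetrabromo-2-(2-bromophenoxy)-7-thiabicyclo[2.2.1]hepta-2,5-diene 7,7-dioxide (racemic, transient) | O=S1(=O)C2(Br)C=C(Oc3ccccc3Br)C1(Br)C(Br)=C2Br
F3 | step 4 | 1,2,3,4-tetrabromo-5-(2-bromophenoxy)benzene | Brc1ccccc1Oc1cc(Br)c(Br)c(Br)c1Br
F4 | step 4 | [2,3,4,5-tetrabromo-6-(2-bromophenoxy)phenyl]magnesium chloride | Cl[Mg]c1c(Br)c(Br)c(Br)c(Br)c1Oc1ccccc1Br
F5 | step 2 | 1-bromo-2-(ethenyloxy)benzene | C=COc1ccccc1Br
F6 | step 2 | 1-bromo-2-(1,2-dibromoethoxy)benzene (racemic) | BrCC(Br)Oc1ccccc1Br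
F7 | step 2 | (Z)-1-bromo-2-[(2-bromoethenyl)oxy]benzene | Br/C=C\Oc1ccccc1Br
F8 | step 5 | trimethyl[2,3,4,5-tetrabromo-6-(2-bromophenoxy)phenoxy]silane | C[Si](C)(C)Oc1c(Br)c(Br)c(Br)c(Br)c1Oc1ccccc1Br
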